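**Plan**

1. Ring A is a cyclohexane whose bonds C1–C2 and C5–C10 both end on the C1–C10 edge. With C3=C4 written in (possible because C4 carries the C19 lactone carbonyl) it is a Diels–Alder retron: diene C2=C3–C4=C5 (a 3-vinylbutenolide, the 19,6-olide itself) and dienophile C10≡C1 (a silyl ynone with its carbonyl at C20).
2. C20 (on C10) and C6–C7 (on C5) both hang on the arene (C9, C8), so the cycloaddition is intramolecular and closes the seven-membered ring B together with ring A.
3. Further cuts: C7–C8 (aryl Grignard + (R)-epichlorohydrin), C9–C20 (aryllithium + Weinreb amide), O–C19 and C4=C5 (ester, enyne metathesis).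
4. Forward order: arene → two side chains → butenolide → rings A and B in one step → C4 methyl, oxygen moved from C20 to C1, C6=C7 → quinone last.
5. Stereochemistry: C6 from (R)-epichlorohydrin (sacrificial, sp2 at the end) sets C5 through the tether; C4 follows from the cis-fused lactone enolate; C1 from axial hydride delivery.
6. Helpers: SiMe3 on C1 (masks the alkyne C–H, blocks 1,4-reduction, marks C1 for oxygen) and MOM on O12; both leave in step 15.

Key step: step 13

Remark on the chemistry: atoms are numbered as in icetexanes (ring A = C1–C5, C10; ring B = C5, C6, C7, C8, C9, C20, C10; arene = C8, C9, C11–C14; lactone C19(=O)–O–C6; α = the face of H5), and the final oxidation is assumed to work best on the free C12 phenol.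

**Step 1**
Reactants: 1 1,2,4-trimethoxybenzene
Product: 3 2-(2,3,6-trimethoxyphenyl)propan-2-ol, via aryllithium 2 (not isolated)
Conditions: n-BuLi, THF, 0 °C → rt; acetone, −78 °C → rt; H2O
Reagents that add atoms: acetone, CC(C)=O
Why: Directed ortho-lithiation should occur at the position flanked by two methoxy groups, and the aryllithium adds to acetone.

**Step 2**
Reactants: 3 2-(2,3,6-trimethoxyphenyl)propan-2-ol
Product: 4 1,2,4-trimethoxy-3-(propan-2-yl)benzene
Conditions: Et3SiH, CF3CO2H, CH2Cl2, 0 °C → rt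
Reagents that add atoms: none
Why: Ionic hydrogenation, in which the tertiary benzylic cation is trapped by silane hydride.

**Step 3**
Reactants: 4 1,2,4-trimethoxy-3-(propan-2-yl)benzene
Product: 5 3,6-dimethoxy-2-(propan-2-yl)phenol
Conditions: BCl3 (1.1 equiv), CH2Cl2, −78 → 0 °C; H2O
Reagents that add atoms: none
Why: Lewis-acid demethylation should take the methoxy group that is twisted out of plane between the isopropyl and a methoxy neighbour and can chelate boron with that neighbour, the usual site selectivity for contiguously substituted aryl methyl ethers.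

**Step 4**
Reactants: 5 3,6-dimethoxy-2-(propan-2-yl)phenol
Product: 6 1,4-dimethoxy-2-(methoxymethoxy)-3-(propan-2-yl)benzene
Conditions: MOMCl, i-Pr2NEt, CH2Cl2, 0 → 40 °C
Reagents that add atoms: chloromethyl methyl ether, COCCl
Why: O-alkylation of the phenol gives an acetal that survives organometallics, hydride, peracid and heat and is cleaved by the aqueous acid of step 15.

**Step 5**
Reactants: 6 1,4-dimethoxy-2-(methoxymethoxy)-3-(propan-2-yl)benzene
Product: 7 1-bromo-2,5-dimethoxy-4-(methoxymethoxy)-3-(propan-2-yl)benzene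
Conditions: NBS, MeCN, 0 °C
Reagents that add atoms: N-bromosuccinimide, O=C1CCC(=O)N1Br
Why: Electrophilic aromatic bromination should go para to OMOM and ortho to a methoxy group (C8), the most activated open position.

**Step 6**
Reactants: 7 1-bromo-2,5-dimethoxy-4-(methoxymethoxy)-3-(propan-2-yl)benzene; 8 (R)-epichlorohydrin
Product: 10 (2R)-1-chloro-3-[2,5-dimethoxy-4-(methoxymethoxy)-3-(propan-2-yl)phenyl]propan-2-ol, via arylmagnesium bromide 9 (not isolated)
Conditions: Mg, THF, 50 °C; then CuI (10 mol%), 8, −40 → −10 °C; H2O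
Reagents that add atoms: none
Why: Copper-catalysed Grignard opening of the epoxide at its CH2 terminus forms C7–C8 and leaves the carbinol stereocentre (the future C6) untouched.

**Step 7**
Reactants: 10 (2R)-1-chloro-3-[2,5-dimethoxy-4-(methoxymethoxy)-3-(propan-2-yl)phenyl]propan-2-ol
Product: 11 (2R)-1-[2-bromo-3,6-dimethoxy-4-(methoxymethoxy)-5-(propan-2-yl)phenyl]-3-chloropropan-2-ol
Conditions: NBS, MeCN, 0 °C
Reagents that add atoms: N-bromosuccinimide, O=C1CCC(=O)N1Br
Why: Only one aromatic position (C9) is left, so the second electrophilic bromination is unambiguous and installs the handle for the C20 unit.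

**Step 8**
Reactants: 11 (2R)-1-[2-bromo-3,6-dimethoxy-4-(methoxymethoxy)-5-(propan-2-yl)phenyl]-3-chloropropan-2-ol
Product: 13 (2R)-1-[2-bromo-3,6-dimethoxy-4-(methoxymethoxy)-5-(propan-2-yl)phenyl]but-3-en-2-ol, via epoxide 12 (not isolated)
Conditions: Me3S+ I− (4 equiv), n-BuLi (3.9 equiv), THF, −10 °C; then 11, −10 °C → rt; H2O
Reagents that add atoms: trimethylsulfonium iodide, C[S+](C)C.[I-]
Why: The ylide first acts as base to close the epoxide, then opens it at CH2, and α',β-elimination of Me2S from the derived betaine ylide gives the one-carbon-homologated allylic alcohol with the stereocentre intact (sulfonium-ylide homologation of a terminal epoxide).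

**Step 9**
Reactants: 14 3-(trimethylsilyl)prop-2-ynoic acid
Product: 15 N-methoxy-N-methyl-3-(trimethylsilyl)prop-2-ynamide
Conditions: MeNH(OMe)·HCl, EDC·HCl, i-Pr2NEt, CH2Cl2, 0 °C → rt
Reagents that add atoms: N,O-dimethylhydroxylamine hydrochloride, CNOC.Cl
Why: Carbodiimide amidation gives the Weinreb amide, with silicon masking the acidic acetylenic C–H for step 10.

**Step 10**
Reactants: 13 (2R)-1-[2-bromo-3,6-dimethoxy-4-(methoxymethoxy)-5-(propan-2-yl)phenyl]but-3-en-2-ol; 15 N-methoxy-N-methyl-3-(trimethylsilyl)prop-2-ynamide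
Product: 17 1-{2-[(2R)-2-hydroxybut-3-en-1-yl]-3,6-dimethoxy-5-(methoxymethoxy)-4-(propan-2-yl)phenyl}-3-(trimethylsilyl)prop-2-yn-1-one, via aryllithium alkoxide 16 (not isolated)
Conditions: n-BuLi (1.05 equiv), then t-BuLi (2.1 equiv), THF, −78 °C; then 15, −78 → −40 °C; H2O
Reagents that add atoms: none
Why: O–H deprotonation, Br/Li exchange and acylation by the Weinreb amide, whose chelated tetrahedral adduct prevents over-addition (Weinreb ketone synthesis); the low temperature keeps the aryllithium from adding to the vinyl group.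

**Step 11**
Reactants: 17 1-{2-[(2R)-2-hydroxybut-3-en-1-yl]-3,6-dimethoxy-5-(methoxymethoxy)-4-(propan-2-yl)phenyl}-3-(trimethylsilyl)prop-2-yn-1-one; 18 prop-2-ynoic acid
Product: 19 (2R)-1-{3,6-dimethoxy-4-(methoxymethoxy)-5-(propan-2-yl)-2-[3-(trimethylsilyl)prop-2-ynoyl]phenyl}but-3-en-2-yl prop-2-ynoate
Conditions: DCC, DMAP (5 mol%), CH2Cl2, −20 → 0 °C
Reagents that add atoms: none
Why: Steglich esterification of the secondary allylic alcohol proceeds with retention at C6, and the low temperature limits amine addition to the propiolate.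

**Step 12**
Reactants: 19 (2R)-1-{3,6-dimethoxy-4-(methoxymethoxy)-5-(propan-2-yl)-2-[3-(trimethylsilyl)prop-2-ynoyl]phenyl}but-3-en-2-yl prop-2-ynoate
Product: 20 (5R)-5-({3,6-dimethoxy-4-(methoxymethoxy)-5-(propan-2-yl)-2-[3-(trimethylsilyl)prop-2-ynoyl]phenyl}methyl)-3-ethenylfuran-2(5H)-one
Conditions: second-generation Grubbs catalyst RuCl2(=CHPh)(PCy3)(H2IMes) (10 mol%), ethylene (1 atm), toluene (5 mM), 60 °C; silica plug, solution used at once
Reagents that add atoms: none
Why: Ring-closing enyne metathesis, a known route from allyl propiolates to 3-vinylbutenolides: the Ru alkylidene formed at the terminal alkene adds to the propiolate alkyne in the exo mode, closing C4=C5 and releasing the C3=C2 vinyl group, while the silyl-capped ketone-conjugated alkyne should be too hindered and electron-poor to engage the catalyst.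

**Step 13**
Reactants: 20 (5R)-5-({3,6-dimethoxy-4-(methoxymethoxy)-5-(propan-2-yl)-2-[3-(trimethylsilyl)prop-2-ynoyl]phenyl}methyl)-3-ethenylfuran-2(5H)-one
Product: 21 11,14-dimethoxy-12-(methoxymethoxy)-20-oxo-1-(trimethylsilyl)-18-noricetexa-1(10),3,8,11,13-pentaen-19,6β-olide (5αH)
Conditions: toluene (5 mM), BHT (cat.), 130 °C, sealed vessel, argon
Reagents that add atoms: none
Why: Thermal, concerted but asynchronous [4+2] cycloaddition of the 3-vinylbutenolide diene (C2=C3–C4=C5) with the silyl ynone (C10≡C1) should form C1–C2 and C5–C10 at once; the closest known reaction type is the type 1 intramolecular Diels–Alder reaction of ynone dienophiles, and 3-vinylbutenolides are known to be reactive Diels–Alder dienes. Ring A is closed by the cycloaddition itself (both new bonds), and the seven-membered ring B is closed in the fused mode by the C5–C10 bond, the tether C6–C7–C8–C9–C20 being pre-organised by the ortho-disubstituted arene and the carbonyl. The only new stereocentre, C5, is controlled by C6: the ynone is tied to C7 and can reach the planar butenolide only on the face that carries C7, so C10 adds cis to C7 and H5 comes out cis to H6, which with (R)-C6 is the 5α-H of the target. C1 and C10 stay sp2 because the dienophile is an alkyne, so no endo/exo question arises. The step needs regioselectivity (C10 to C5, C1 to C2), secured by the tether because the crossed mode would require a bridged eight-membered ring, and it must outrun [4+2] dimerisation of the diene, secured by high dilution, BHT and the strong activation of the ynone.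

**Step 14**
Reactants: 21 11,14-dimethoxy-12-(methoxymethoxy)-20-oxo-1-(trimethylsilyl)-18-noricetexa-1(10),3,8,11,13-pentaen-19,6β-olide (5αH)
Product: 23 20-hydroxy-11,14-dimethoxy-12-(methoxymethoxy)-1-(trimethylsilyl)icetexa-1(10),8,11,13-tetraen-19,6β-olide (5αH; both C20 epimers), via lithium enolate 22 (not isolated)
Conditions: LiBH(s-Bu)3 (2.5 equiv), THF, −78 → −30 °C; then MeI (6 equiv), HMPA, −78 → 0 °C; H2O
Reagents that add atoms: iodomethane, CI
Why: The hindered hydride should add 1,4 to the unsaturated lactone (at C3) and, because silicon blocks the β-carbon of the enone, only 1,2 to the C20 ketone; the lactone enolate is then C-methylated on the face away from ring B, the only trajectory that keeps the lactone cis-fused to ring A, so the methyl ends up cis to H5 (reductive alkylation).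

**Step 15**
Reactants: 23 20-hydroxy-11,14-dimethoxy-12-(methoxymethoxy)-1-(trimethylsilyl)icetexa-1(10),8,11,13-tetraen-19,6β-olide (5αH; both C20 epimers)
Product: 25 12-hydroxy-11,14-dimethoxy-1-oxoicetexa-8,10(20),11,13-tetraen-19,6β-olide (5αH), via epoxysilane 24 (not isolated)
Conditions: m-CPBA (1.2 equiv), CH2Cl2, 0 °C; then 3 M aq. HCl, THF, 45 °C
Reagents that add atoms: water, O
Why: Hydroxyl-directed peracid epoxidation of the electron-rich vinylsilane gives the α,β-epoxysilane; aqueous acid opens it at the silicon-bearing C1, Peterson elimination of the β-hydroxysilane leaves the C1 enol, whose push expels the benzylic C20 hydroxyl to give the C1 ketone conjugated with the C10=C20 alkene, and the same acid cleaves the MOM acetal (vinylsilane as masked ketone, then E1-type dehydration).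

**Step 16**
Reactants: 25 12-hydroxy-11,14-dimethoxy-1-oxoicetexa-8,10(20),11,13-tetraen-19,6β-olide (5αH)
Product: 27 12-hydroxy-11,14-dimethoxy-1-oxoicetexa-6,8,10(20),11,13-pentaen-19,6-olide (5αH), via para-quinone methide 26 (not isolated)
Conditions: DDQ (1.05 equiv), 1,4-dioxane, 20 °C
Reagents that add atoms: none
Why: DDQ should oxidise the free C12 phenol, which is para to C8, to the para-quinone methide (C7=C8), and tautomerisation with loss of H6 restores the arene and leaves the C6=C7 enol lactone; C7 alone is addressed because H5 is not in conjugation with the phenol oxygen (dehydrogenation of para-alkylphenols via quinone methides).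

**Step 17**
Reactants: 27 12-hydroxy-11,14-dimethoxy-1-oxoicetexa-6,8,10(20),11,13-pentaen-19,6-olide (5αH)
Product: 28 1β,12-dihydroxy-11,14-dimethoxyicetexa-6,8,10(20),11,13-pentaen-19,6-olide (5αH)
Conditions: NaBH4, CeCl3·7H2O, MeOH–THF, −78 °C
Reagents that add atoms: none
Why: Luche 1,2-reduction of the enone, in which the small hydride should attack C1 axially from the α face (the side of H5 and H3α) to give the equatorial 1β-alcohol, while the enol lactone and phenol are inert at −78 °C.

**Step 18**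
Reactants: 28 1β,12-dihydroxy-11,14-dimethoxyicetexa-6,8,10(20),11,13-pentaen-19,6-olide (5αH)
Product: 29 target
Conditions: (NH4)2Ce(NO3)6 (2.5 equiv), MeCN–H2O (3:1), 0 °C
Reagents that add atoms: water, O
Why: Tetravalent cerium oxidises the electron-rich 11,14-dimethoxy-12-phenol, water adds at the methoxy-bearing carbons and methanol is lost (oxidative demethylation), which should give the 12-hydroxy-11,14-quinone directly.

**Compound list**

1 | 1,2,4-trimethoxybenzene | COc1ccc(OC)c(OC)c1 | starting material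
2 | (2,3,6-trimethoxyphenyl)lithium | COc1ccc(OC)c(OC)c1[Li] | intermediate (not isolated)
3 | 2-(2,3,6-trimethoxyphenyl)propan-2-ol | COc1ccc(OC)c(OC)c1C(C)(C)O | intermediate
4 | 1,2,4-trimethoxy-3-(propan-2-yl)benzene | COc1ccc(OC)c(OC)c1C(C)C | intermediate
5 | 3,6-dimethoxy-2-(propan-2-yl)phenol | COc1ccc(OC)c(O)c1C(C)C | intermediate
6 | 1,4-dimethoxy-2-(methoxymethoxy)-3-(propan-2-yl)benzene | COc1ccc(OC)c(OCOC)c1C(C)C | intermediate
7 | 1-bromo-2,5-dimethoxy-4-(methoxymethoxy)-3-(propan-2-yl)benzene | COc1c(C(C)C)c(OCOC)c(OC)cc1Br | intermediate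
8 | (R)-epichlorohydrin, (2R)-2-(chloromethyl)oxirane | ClC[C@H]1CO1 | starting material
9 | [2,5-dimethoxy-4-(methoxymethoxy)-3-(propan-2-yl)phenyl]magnesium bromide | COc1c(C(C)C)c(OCOC)c(OC)cc1[Mg]Br | intermediate (not isolated)
10 | (2R)-1-chloro-3-[2,5-dimethoxy-4-(methoxymethoxy)-3-(propan-2-yl)phenyl]propan-2-ol | COc1c(C(C)C)c(OCOC)c(OC)cc1C[C@@H](O)CCl | intermediate
11 | (2R)-1-[2-bromo-3,6-dimethoxy-4-(methoxymethoxy)-5-(propan-2-yl)phenyl]-3-chloropropan-2-ol | COc1c(C(C)C)c(OCOC)c(OC)c(Br)c1C[C@@H](O)CCl | intermediate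
12 | (2R)-2-{[2-bromo-3,6-dimethoxy-4-(methoxymethoxy)-5-(propan-2-yl)phenyl]methyl}oxirane | COc1c(C(C)C)c(OCOC)c(OC)c(Br)c1C[C@@H]2CO2 | intermediate (not isolated)
13 | (2R)-1-[2-bromo-3,6-dimethoxy-4-(methoxymethoxy)-5-(propan-2-yl)phenyl]but-3-en-2-ol | COc1c(C(C)C)c(OCOC)c(OC)c(Br)c1C[C@@H](O)C=C | intermediate
14 | 3-(trimethylsilyl)prop-2-ynoic acid | C[Si](C)(C)C#CC(=O)O | starting material
15 | N-methoxy-N-methyl-3-(trimethylsilyl)prop-2-ynamide | CON(C)C(=O)C#C[Si](C)(C)C | intermediate
16 | C9-lithiated lithium alkoxide of 13 | COc1c(C(C)C)c(OCOC)c(OC)c([Li])c1C[C@@H](O[Li])C=C | intermediate (not isolated)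
17 | 1-{2-[(2R)-2-hydroxybut-3-en-1-yl]-3,6-dimethoxy-5-(methoxymethoxy)-4-(propan-2-yl)phenyl}-3-(trimethylsilyl)prop-2-yn-1-one | COc1c(C(C)C)c(OCOC)c(OC)c(C(=O)C#C[Si](C)(C)C)c1C[C@@H](O)C=C | intermediate
18 | prop-2-ynoic acid | C#CC(=O)O | starting material
19 | (2R)-1-{3,6-dimethoxy-4-(methoxymethoxy)-5-(propan-2-yl)-2-[3-(trimethylsilyl)prop-2-ynoyl]phenyl}but-3-en-2-yl prop-2-ynoate | COc1c(C(C)C)c(OCOC)c(OC)c(C(=O)C#C[Si](C)(C)C)c1C[C@@H](OC(=O)C#C)C=C | intermediate
20 | (5R)-5-({3,6-dimethoxy-4-(methoxymethoxy)-5-(propan-2-yl)-2-[3-(trimethylsilyl)prop-2-ynoyl]phenyl}methyl)-3-ethenylfuran-2(5H)-one | COc1c(C(C)C)c(OCOC)c(OC)c(C(=O)C#C[Si](C)(C)C)c1C[C@H]2OC(=O)C(C=C)=C2 | intermediate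
21 | 11,14-dimethoxy-12-(methoxymethoxy)-20-oxo-1-(trimethylsilyl)-18-noricetexa-1(10),3,8,11,13-pentaen-19,6β-olide (5αH, 6αH) | COc1c(C(C)C)c(OCOC)c(OC)c2c1C[C@H]3OC(=O)C4=CCC([Si](C)(C)C)=C(C2=O)[C@@H]34 | intermediate
22 | dilithium salt: C19 lactone enolate and C20 alkoxide of reduced 21 | COc1c(C(C)C)c(OCOC)c(OC)c2c1C[C@H]3OC(O[Li])=C4CCC([Si](C)(C)C)=C(C2O[Li])[C@@H]34 | intermediate (not isolated)
23 | 20-hydroxy-11,14-dimethoxy-12-(methoxymethoxy)-1-(trimethylsilyl)icetexa-1(10),8,11,13-tetraen-19,6β-olide (4α-methyl, 5αH; both C20 epimers) | COc1c(C(C)C)c(OCOC)c(OC)c2c1C[C@H]3OC(=O)[C@@]4(C)CCC([Si](C)(C)C)=C(C2O)[C@@H]34 | intermediate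
24 | 1,10-epoxide of 23 (α,β-epoxysilane) | COc1c(C(C)C)c(OCOC)c(OC)c2c1C[C@H]3OC(=O)[C@@]4(C)CCC5([Si](C)(C)C)OC5(C2O)[C@@H]34 | intermediate (not isolated)
25 | 12-hydroxy-11,14-dimethoxy-1-oxoicetexa-8,10(20),11,13-tetraen-19,6β-olide (5αH) | COc1c(C(C)C)c(O)c(OC)c2c1C[C@H]3OC(=O)[C@@]4(C)CCC(=O)C(=C2)[C@@H]34 | intermediate
26 | para-quinone methide of 25 (12-oxo, C7=C8) | COC1=C(C(C)C)C(=O)C(OC)=C2C1=C[C@H]3OC(=O)[C@@]4(C)CCC(=O)C(=C2)[C@@H]34 | intermediate (not isolated)
27 | 12-hydroxy-11,14-dimethoxy-1-oxoicetexa-6,8,10(20),11,13-pentaen-19,6-olide (5αH) | COc1c(C(C)C)c(O)c(OC)c2c1C=C3OC(=O)[C@@]4(C)CCC(=O)C(=C2)[C@@H]34 | intermediate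
28 | 1β,12-dihydroxy-11,14-dimethoxyicetexa-6,8,10(20),11,13-pentaen-19,6-olide (5αH) | COc1c(C(C)C)c(O)c(OC)c2c1C=C3OC(=O)[C@@]4(C)CC[C@@H](O)C(=C2)[C@@H]34 | intermediate
29 | 1β,12-dihydroxy-11,14-dioxoicetexa-6,8,10(20),12-tetraen-19,6-olide | CC(C)C1=C(O)C(=O)C2=C(C=C3OC(=O)[C@@]4(C)CC[C@@H](O)C(=C2)[C@@H]34)C1=O | target

**Step count and risks**

Total steps: 18. Longest linear sequence: 17 (steps 1–8 and 10–18, from 1).

Steps most likely to fail:

Step 13. The cycloaddition may stall because the silyl group and the twisted aryl ketone slow the approach of the ynone, which would leave time for intermolecular [4+2] dimerisation of the vinylbutenolide. The fallback changes the dienophile and, with it, the way the C1 oxygen is brought in. It sets out from 20: Bu4NF/AcOH (1:1) in THF at −20 °C removes the silyl group to give the terminal ynone F1, an unhindered dienophile that should cyclise in toluene at 80 °C to the des-silyl cycloadduct F2. NaBH4/CeCl3 then gives the C20 allylic alcohol F3; LiN(SiMe3)2 (1 equiv) followed by LiBH(s-Bu)3 and MeI gives the C4-methylated lactone F4; 1,3-transposition catalysed by Ph3SiOReO3 moves the oxygen to C1 and gives the arene-conjugated allylic alcohol F5; MnO2 gives the MOM-protected enone F6; 3 M HCl in THF removes the MOM group and the route is rejoined at 25.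

Step 12. Enyne metathesis may fail to turn over on the electron-poor propiolate (catalyst tied up by the alkynes), or the product diene may dimerise during work-up. The fallback builds the butenolide by alkene metathesis and adds the vinyl group by cross-coupling. It sets out from 17: acryloyl chloride/Et3N gives the acrylate F7; ring-closing metathesis with second-generation Grubbs catalyst RuCl2(=CHPh)(PCy3)(H2IMes) gives the 3-unsubstituted butenolide F8; α-iodination with I2/pyridine gives the 3-iodobutenolide F9; Stille coupling with tributyl(vinyl)stannane (Pd2(dba)3, AsPh3) comes back to the route at 20.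

Step 15. Peracid attack on the tetrasubstituted vinylsilane may be too slow, or ionisation at the benzylic C20 carbinol may outrun opening of the hindered epoxysilane and divert material into skeletal rearrangement. The fallback replaces the epoxysilane by a vinylogous-ester carbonyl transposition. It sets out from 23: ipso-iododesilylation with NIS (MeCN, 0 °C) gives the vinyl iodide F10; Dess–Martin periodinane gives the β-iodoenone F11; addition–elimination with NaOMe in MeOH at 0 °C gives the vinylogous ester F12; NaBH4/CeCl3 gives the allylic alcohol F13; 3 M HCl in THF then effects the Stork–Danheiser transposition together with MOM cleavage and returns to the route at 25.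

**Further compounds**

F1 | step 13 | (5R)-5-{[3,6-dimethoxy-4-(methoxymethoxy)-5-(propan-2-yl)-2-(prop-2-ynoyl)phenyl]methyl}-3-ethenylfuran-2(5H)-one | COc1c(C(C)C)c(OCOC)c(OC)c(C(=O)C#C)c1C[C@H]2OC(=O)C(C=C)=C2
F2 | step 13 | 11,14-dimethoxy-12-(methoxymethoxy)-20-oxo-18-noricetexa-1(10),3,8,11,13-pentaen-19,6β-olide (5αH) | COc1c(C(C)C)c(OCOC)c(OC)c2c1C[C@H]3OC(=O)C4=CCC=C(C2=O)[C@@H]34
F3 | step 13 | 20-hydroxy-11,14-dimethoxy-12-(methoxymethoxy)-18-noricetexa-1(10),3,8,11,13-pentaen-19,6β-olide (5αH) | COc1c(C(C)C)c(OCOC)c(OC)c2c1C[C@H]3OC(=O)C4=CCC=C(C2O)[C@@H]34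
F4 | step 13 | 20-hydroxy-11,14-dimethoxy-12-(methoxymethoxy)icetexa-1(10),8,11,13-tetraen-19,6β-olide (5αH) | COc1c(C(C)C)c(OCOC)c(OC)c2c1C[C@H]3OC(=O)[C@@]4(C)CCC=C(C2O)[C@@H]34
F5 | step 13 | 1-hydroxy-11,14-dimethoxy-12-(methoxymethoxy)icetexa-8,10(20),11,13-tetraen-19,6β-olide (5αH) | COc1c(C(C)C)c(OCOC)c(OC)c2c1C[C@H]3OC(=O)[C@@]4(C)CCC(O)C(=C2)[C@@H]34
F6 | step 13 | 11,14-dimethoxy-12-(methoxymethoxy)-1-oxoicetexa-8,10(20),11,13-tetraen-19,6β-olide (5αH) | COc1c(C(C)C)c(OCOC)c(OC)c2c1C[C@H]3OC(=O)[C@@]4(C)CCC(=O)C(=C2)[C@@H]34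
F7 | step 12 | (2R)-1-{3,6-dimethoxy-4-(methoxymethoxy)-5-(propan-2-yl)-2-[3-(trimethylsilyl)prop-2-ynoyl]phenyl}but-3-en-2-yl prop-2-enoate | COc1c(C(C)C)c(OCOC)c(OC)c(C(=O)C#C[Si](C)(C)C)c1C[C@@H](OC(=O)C=C)C=C
F8 | step 12 | (5R)-5-({3,6-dimethoxy-4-(methoxymethoxy)-5-(propan-2-yl)-2-[3-(trimethylsilyl)prop-2-ynoyl]phenyl}methyl)furan-2(5H)-one | COc1c(C(C)C)c(OCOC)c(OC)c(C(=O)C#C[Si](C)(C)C)c1C[C@H]2OC(=O)C=C2
F9 | step 12 | (5R)-5-({3,6-dimethoxy-4-(methoxymethoxy)-5-(propan-2-yl)-2-[3-(trimethylsilyl)prop-2-ynoyl]phenyl}methyl)-3-iodofuran-2(5H)-one | COc1c(C(C)C)c(OCOC)c(OC)c(C(=O)C#C[Si](C)(C)C)c1C[C@H]2OC(=O)C(I)=C2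
F10 | step 15 | 20-hydroxy-1-iodo-11,14-dimethoxy-12-(methoxymethoxy)icetexa-1(10),8,11,13-tetraen-19,6β-olide (5αH) | COc1c(C(C)C)c(OCOC)c(OC)c2c1C[C@H]3OC(=O)[C@@]4(C)CCC(I)=C(C2O)[C@@H]34
F11 | step 15 | 1-iodo-11,14-dimethoxy-12-(methoxymethoxy)-20-oxoicetexa-1(10),8,11,13-tetraen-19,6β-olide (5αH) | COc1c(C(C)C)c(OCOC)c(OC)c2c1C[C@H]3OC(=O)[C@@]4(C)CCC(I)=C(C2=O)[C@@H]34
F12 | step 15 | 1,11,14-trimethoxy-12-(methoxymethoxy)-20-oxoicetexa-1(10),8,11,13-tetraen-19,6β-olide (5αH) | COc1c(C(C)C)c(OCOC)c(OC)c2c1C[C@H]3OC(=O)[C@@]4(C)CCC(OC)=C(C2=O)[C@@H]34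
F13 | step 15 | 20-hydroxy-1,11,14-trimethoxy-12-(methoxymethoxy)icetexa-1(10),8,11,13-tetraen-19,6β-olide (5αH) | COc1c(C(C)C)c(OCOC)c(OC)c2c1C[C@H]3OC(=O)[C@@]4(C)CCC(OC)=C(C2O)[C@@H]34
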